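Numbering (cembrane): C1 = lactone β-CH, C14 = lactone O–CH, C13 = CHOH, C12 = CHMe, C9–C11 = (CH2)3, C8 = C(=C19H2), C7 and C4 = the two oxolane C–O carbons, C3 = CHOH, C15=C17 = lactone methylene, C16 = lactone C=O.
Enabling feature: the oxolane O ties C4 to C7, which lie 1,4 across the 14-membered carbocycle, and it is flanked by C3–OH and C8=C19. C3/C4/C7/C8 are thus the four carbons of an oxidised 1,5-diene, and (3R,4S,7R) is what one all-(R) bis-epoxide of a C3=C4/C7=C8 diene gives when O7 opens C4.
Cuts, in order: oxolane O–C4 (with one H on C19 replaced by SiMe3 as trigger); the two epoxide oxygens; C7=C8 (metathesis); C1–C14 and lactone C16–O (Barbier/lactonisation); then C9–C10 and C12–C13 in the aldehyde half, and C1–C15, C2–C3 and C4–CH3 in the bromide half.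
Forward ring order: γ-lactone (step 10), 14-membered carbocycle (step 11), two temporary oxiranes (step 12), oxolane last (step 13).
Stereochemistry: C12/C13 come from a Brown (Z)-crotylboration. C14/C1 come from a chelate-controlled chair addition of a Z-allylindium, relayed from C13. C3, C7 and the oxirane C4 come from the D-fructose-derived Shi ketone, and C4 is then inverted in the key step.
Helper: the CH2SiMe3 group on C8 is the only one. It makes the geometry of the ring-closing alkene irrelevant, fixes the direction and alkene regiochemistry of the cascade, and leaves in the key step. No protecting group is carried past step 4.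

Key step: step 13

Remark: ring closure in step 11 may give either C7=C8 geometry. Both are taken on together because C8 becomes trigonal again in step 13; 25 and 26 are drawn as the isomer with C6 and C9 trans.

Step 1
Reactants: 1 cis-but-2-ene; 2 (tert-butyldimethylsilyloxy)acetaldehyde
Product: 5 (2R,3S)-1-(tert-butyldimethylsilyloxy)-3-methylpent-4-en-2-ol, via (Z)-crotylpotassium 3 (not isolated), via (Z)-crotylbis(isopinocampheyl)borane 4 (not isolated)
Conditions: n-BuLi, KOt-Bu, THF, −78 → −45 °C; (+)-Ipc2BOMe [from (−)-α-pinene], −78 °C; BF3·OEt2; 2, −78 °C; then NaOH, H2O2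
Reagents that add atoms: none
Why: Brown asymmetric crotylboration, in which the Z-crotylborane reacts through a closed chair transition state to give the syn C12-Me/C13-OH pair and the isopinocampheyl groups direct attack to the Re face of 2, which sets (12S,13R).

Step 2
Reactants: 5 (2R,3S)-1-(tert-butyldimethylsilyloxy)-3-methylpent-4-en-2-ol
Product: 6 (3S,4R)-4,5-bis(tert-butyldimethylsilyloxy)-3-methylpent-1-ene
Conditions: TBSCl, imidazole, DMF, rt
Reagents that add atoms: TBSCl, CC(C)(C)[Si](C)(C)Cl
Why: Standard silylation masks the C13 hydroxyl so that it consumes neither borane nor alkoxide base in step 3, and no stereocentre is touched.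

Step 3
Reactants: 6 (3S,4R)-4,5-bis(tert-butyldimethylsilyloxy)-3-methylpent-1-ene; 7 2-(chloromethyl)allyltrimethylsilane
Product: 9 [(6S,7R)-7,8-bis(tert-butyldimethylsilyloxy)-6-methyl-2-methylideneoctyl]trimethylsilane, via B-alkyl-9-BBN 8 (not isolated)
Conditions: (9-BBN-H)2, THF, 60 °C; then KOt-Bu, CuOAc (10 mol %), 7, THF, 60 °C
Reagents that add atoms: none
Why: Anti-Markovnikov hydroboration of the only alkene followed by copper-catalysed allyl–alkyl coupling of the B-alkyl-9-BBN borate with the allylic chloride forms C9–C10, and SN2 and SN2′ attack on 7 give the same product because both allyl termini are CH2.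

Step 4
Reactants: 9 [(6S,7R)-7,8-bis(tert-butyldimethylsilyloxy)-6-methyl-2-methylideneoctyl]trimethylsilane
Product: 10 (2R,3S)-3-methyl-7-[(trimethylsilyl)methyl]oct-7-ene-1,2-diol
Conditions: TBAF, AcOH (1:1), THF, rt
Reagents that add atoms: none
Why: Buffered fluoride cleaves both O–Si bonds, while the C-bound allylic SiMe3 group has no leaving group or electrophile to drive its loss and should survive.

Step 5
Reactants: 10 (2R,3S)-3-methyl-7-[(trimethylsilyl)methyl]oct-7-ene-1,2-diol
Product: 11 (2R,3S)-2-hydroxy-3-methyl-7-[(trimethylsilyl)methyl]oct-7-enal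
Conditions: TEMPO (10 mol %), PhI(OAc)2, CH2Cl2, 0 °C → rt; used crude
Reagents that add atoms: none
Why: The TEMPO/PhI(OAc)2 oxidation takes the unhindered primary alcohol of the 1,2-diol much faster than the secondary one and stops at the aldehyde in dry CH2Cl2, so C13 keeps the free hydroxyl needed for chelation in step 10.

Step 6
Reactants: 12 hex-1-en-5-yne; 13 oxirane
Product: 16 (3E)-4-methylocta-3,7-dien-1-ol, via alkenyldimethylalane 14 (not isolated), via lithium alkenylalanate 15 (not isolated)
Conditions: Me3Al, Cp2ZrCl2 (25 mol %), CH2Cl2, rt; n-BuLi, THF–hexane, −78 °C; 13, −30 °C → rt; aq. work-up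
Reagents that add atoms: trimethylaluminium, C[Al](C)C
Why: Negishi zirconium-catalysed carboalumination adds Me and Al syn and regioselectively across the terminal alkyne (the monosubstituted alkene is inert), and the derived alanate opens oxirane with retention of geometry, which fixes the E C3=C4 alkene.

Step 7
Reactants: 16 (3E)-4-methylocta-3,7-dien-1-ol
Product: 17 (3E)-4-methylocta-3,7-dienal
Conditions: Dess–Martin periodinane, NaHCO3, CH2Cl2, 0 °C
Reagents that add atoms: none
Why: The buffered Dess–Martin oxidation is neutral and fast, so it should give the β,γ-unsaturated aldehyde without migration of the C3=C4 alkene into conjugation.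

Step 8
Reactants: 17 (3E)-4-methylocta-3,7-dienal; 18 methyl propiolate
Product: 20 methyl (5E)-3-hydroxy-6-methyl-2-methylidenedeca-5,9-dienoate (racemic), via α-aluminoacrylate 19 (not isolated)
Conditions: i-Bu2AlH, NMO, THF, 0 °C; 18; then 17, 0 °C → rt
Reagents that add atoms: none
Why: Vinylalumination (hydroalumination of the propiolate to the α-aluminoacrylate, then 1,2-addition) forms C1–C15 and gives the Morita–Baylis–Hillman-type adduct under non-basic conditions that the enolisable aldehyde tolerates, and the racemic carbinol centre is erased in step 9.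

Step 9
Reactants: 20 methyl (5E)-3-hydroxy-6-methyl-2-methylidenedeca-5,9-dienoate
Product: 21 methyl (2Z,5E)-2-(bromomethyl)-6-methyldeca-2,5,9-trienoate
Conditions: NBS, Me2S, CH2Cl2, 0 °C (premixed); then 20, 0 °C → rt
Reagents that add atoms: N-bromosuccinimide, O=C1CCC(=O)N1Br
Why: Corey–Kim-type activation of the Baylis–Hillman alcohol and SN2′ displacement by bromide give the favoured (Z)-2-(bromomethyl)enoate, and the preformed sulfonium salt spares the isolated alkenes.

Step 10
Reactants: 11 (2R,3S)-2-hydroxy-3-methyl-7-[(trimethylsilyl)methyl]oct-7-enal; 21 methyl (2Z,5E)-2-(bromomethyl)-6-methyldeca-2,5,9-trienoate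
Product: 24 (4S,5R)-5-{(1R,2S)-1-hydroxy-2-methyl-6-[(trimethylsilyl)methyl]hept-6-en-1-yl}-3-methylidene-4-[(2E)-3-methylhepta-2,6-dien-1-yl]oxolan-2-one, via allylindium dibromide 22 (not isolated), via syn,syn-dihydroxy ester 23 (not isolated)
Conditions: In powder, THF–H2O (1:1), rt; then PPTS (cat.), PhH, 50 °C
Reagents that add atoms: none
Why: Indium Barbier allylation in water followed by mild acid lactonisation, in which the Z-configured allylindium adds through a chair transition state (C1/C14 syn, hence the cis-lactone) to the aldehyde face left open in the five-membered indium chelate of the free C13 hydroxyl and the carbonyl (C13/C14 syn), and the C14 hydroxyl closes the γ-lactone in preference to a δ-lactone from C13–OH.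

Step 11
Reactants: 24 seco-lactone from step 10
Product: 25 macrocyclic allylsilane (1S,12S,13R,14R)-13-hydroxy-19-(trimethylsilyl)cembra-3E,7,15(17)-trien-16,14-olide
Conditions: Hoveyda–Grubbs II (10 mol %), 1,4-benzoquinone (20 mol %), PhMe, 80 °C, 1 mM, slow addition
Reagents that add atoms: none
Why: Ring-closing metathesis of the monosubstituted C7 alkene onto the 1,1-disubstituted allylsilane alkene at high dilution closes the 14-membered carbocycle, the trisubstituted C3=C4 alkene and the electron-poor α-methylene lactone being poor partners, and no stereocentre is formed because either C7=C8 geometry leads to the same C7 carbinol.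

Step 12
Reactants: 25 macrocyclic allylsilane
Product: 26 (1S,3R,4R,7R,8R,12S,13R,14R)-3,4:7,8-diepoxy-13-hydroxy-19-(trimethylsilyl)cembr-15(17)-en-16,14-olide
Conditions: D-fructose-derived Shi ketone (30 mol % per alkene), Oxone, K2CO3, Bu4NHSO4 (cat.), MeCN–DMM/aq. Na2B4O7–EDTA (pH 10.5), 0 °C; filtration through Et3N-deactivated silica
Reagents that add atoms: potassium peroxymonosulfate (Oxone), [K+].[O-]S(=O)(=O)OO
Why: Shi asymmetric epoxidation, in which the chiral dioxirane attacks both electron-rich trisubstituted alkenes through the spiro transition state that gives (R,R)-epoxides, so reagent control sets C3, C4, C7 and the transient C8, while the electron-poor α-methylene lactone is left alone and the basic buffer keeps the acid-labile silyl epoxide intact.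

Step 13
Reactants: 26 bis-epoxide
Product: 28 uprolide D, via hydroxy epoxide 27 (not isolated)
Conditions: CSA (10 mol %), water-saturated CH2Cl2, −20 → 0 °C
Reagents that add atoms: none
Why: Proposed new method: CSA protonates the oxirane that carries the CH2SiMe3 group, its C8–O bond ionises with hyperconjugative help from the C19–Si bond and water removes silicon (a vinylogous Peterson elimination), which lays down the C8=C19 methylene and frees the C7 hydroxyl of 27. That hydroxyl, held 1,4 to C4 across the carbocycle, then attacks the acid-activated C3–C4 oxirane at its tertiary carbon from the rear, a transannular 5-exo-tet closure that forms the oxolane and releases the C3 hydroxyl. The closest known reaction types are the epoxidation/desilylative opening of allylsilanes to transposed allylic alcohols and the acid-catalysed 5-exo cyclisation of γ,δ-epoxy alcohols used in epoxide-opening cascades; new is their coupling into one silicon-triggered cascade across a macrocycle. C4 is set by inversion (4R oxirane carbon to 4S ether carbon), whereas C3 and C7 keep the C–O bonds made in step 12, so the (3R,4R,7R) array can give only the (3R,4S,7R) cis-2,5-bridged oxolane. The step needs direction, alkene regiochemistry, ring-size and hydroxyl selectivity: the β-silicon effect makes the C7–C8 oxirane the first to open and lets Si rather than a C9 proton leave (no endocyclic alkene, no 4,8-bridged oxane), the tertiary C4 makes electronic and 5-exo preferences coincide against 6-endo attack at C3, and the C13 hydroxyl could reach only the secondary C3 and should therefore be slower.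

Compound list
1 | cis-but-2-ene | C/C=C\C | starting material
2 | (tert-butyldimethylsilyloxy)acetaldehyde | O=CCO[Si](C)(C)C(C)(C)C | starting material
3 | (Z)-crotylpotassium | [K+].[CH2-]/C=C\C | intermediate
4 | (Z)-crotylbis(isopinocampheyl)borane, Ipc from (−)-α-pinene | C/C=C\CB([C@H]1C[C@H]2C[C@@H]([C@@H]1C)C2(C)C)[C@H]1C[C@H]2C[C@@H]([C@@H]1C)C2(C)C | intermediate
5 | (2R,3S)-1-(tert-butyldimethylsilyloxy)-3-methylpent-4-en-2-ol | C=C[C@H](C)[C@@H](O)CO[Si](C)(C)C(C)(C)C | intermediate
6 | (3S,4R)-4,5-bis(tert-butyldimethylsilyloxy)-3-methylpent-1-ene | C=C[C@H](C)[C@@H](O[Si](C)(C)C(C)(C)C)CO[Si](C)(C)C(C)(C)C | intermediate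
7 | 2-(chloromethyl)allyltrimethylsilane | C=C(CCl)C[Si](C)(C)C | starting material
8 | B-alkyl-9-BBN from 6 (boron on C10) | B1(CC[C@H](C)[C@@H](O[Si](C)(C)C(C)(C)C)CO[Si](C)(C)C(C)(C)C)C2CCCC1CCC2 | intermediate
9 | [(6S,7R)-7,8-bis(tert-butyldimethylsilyloxy)-6-methyl-2-methylideneoctyl]trimethylsilane | C=C(C[Si](C)(C)C)CCC[C@H](C)[C@@H](O[Si](C)(C)C(C)(C)C)CO[Si](C)(C)C(C)(C)C | intermediate
10 | (2R,3S)-3-methyl-7-[(trimethylsilyl)methyl]oct-7-ene-1,2-diol | C=C(C[Si](C)(C)C)CCC[C@H](C)[C@@H](O)CO | intermediate
11 | (2R,3S)-2-hydroxy-3-methyl-7-[(trimethylsilyl)methyl]oct-7-enal | C=C(C[Si](C)(C)C)CCC[C@H](C)[C@@H](O)C=O | intermediate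
12 | hex-1-en-5-yne | C#CCCC=C | starting material
13 | oxirane | C1CO1 | starting material
14 | (E)-(2-methylhexa-1,5-dienyl)dimethylalane | C[Al](C)/C=C(\C)CCC=C | intermediate
15 | lithium butyl[(E)-2-methylhexa-1,5-dienyl]dimethylalanate | [Li+].CCCC[Al-](C)(C)/C=C(\C)CCC=C | intermediate
16 | (3E)-4-methylocta-3,7-dien-1-ol | OCC/C=C(\C)CCC=C | intermediate
17 | (3E)-4-methylocta-3,7-dienal | O=CC/C=C(\C)CCC=C | intermediate
18 | methyl propiolate | C#CC(=O)OC | starting material
19 | [1-(methoxycarbonyl)vinyl]diisobutylalane | C=C(C(=O)OC)[Al](CC(C)C)CC(C)C | intermediate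
20 | methyl (5E)-3-hydroxy-6-methyl-2-methylidenedeca-5,9-dienoate, racemic at C3 | C=C(C(=O)OC)C(O)C/C=C(\C)CCC=C | intermediate
21 | methyl (2Z,5E)-2-(bromomethyl)-6-methyldeca-2,5,9-trienoate | COC(=O)/C(CBr)=C/C/C=C(\C)CCC=C | intermediate
22 | allylindium reagent from 21, drawn as its RInBr2 component | COC(=O)/C(C[In](Br)Br)=C/C/C=C(\C)CCC=C | intermediate
23 | methyl (3S,4R,5R,6S)-4,5-dihydroxy-6-methyl-2-methylidene-3-[(2E)-3-methylhepta-2,6-dien-1-yl]-10-[(trimethylsilyl)methyl]undec-10-enoate | C=C(C[Si](C)(C)C)CCC[C@H](C)[C@@H](O)[C@H](O)[C@@H](C/C=C(\C)CCC=C)C(=C)C(=O)OC | intermediate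
24 | (4S,5R)-5-{(1R,2S)-1-hydroxy-2-methyl-6-[(trimethylsilyl)methyl]hept-6-en-1-yl}-3-methylidene-4-[(2E)-3-methylhepta-2,6-dien-1-yl]oxolan-2-one | C=C(C[Si](C)(C)C)CCC[C@H](C)[C@@H](O)[C@@H]1OC(=O)C(=C)[C@@H]1C/C=C(\C)CCC=C | intermediate
25 | (1S,12S,13R,14R)-13-hydroxy-19-(trimethylsilyl)cembra-3E,7,15(17)-trien-16,14-olide, drawn with C6 and C9 trans | C1/C=C(\C[Si](C)(C)C)CCC[C@H](C)[C@@H](O)[C@@H]2OC(=O)C(=C)[C@@H]2C/C=C(\C)C1 | intermediate
26 | (1S,3R,4R,7R,8R,12S,13R,14R)-3,4:7,8-diepoxy-13-hydroxy-19-(trimethylsilyl)cembr-15(17)-en-16,14-olide | C1[C@H]2O[C@]2(C[Si](C)(C)C)CCC[C@H](C)[C@@H](O)[C@@H]3OC(=O)C(=C)[C@@H]3C[C@H]4O[C@]4(C)C1 | intermediate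
27 | (1S,3R,4R,7R,12S,13R,14R)-3,4-epoxy-7,13-dihydroxycembra-8(19),15(17)-dien-16,14-olide | C1[C@@H](O)C(=C)CCC[C@H](C)[C@@H](O)[C@@H]2OC(=O)C(=C)[C@@H]2C[C@H]3O[C@]3(C)C1 | intermediate
28 | uprolide D, (1S,3R,4S,7R,12S,13R,14R) | C=C1CCC[C@H](C)[C@@H](O)[C@@H]2OC(=O)C(=C)[C@@H]2C[C@@H](O)[C@]2(C)CC[C@H]1O2 | target

Total step count: 13. Longest linear sequence: 9 (steps 1–5, then 10–13). The bromide branch (steps 6–9) joins at step 10.

Steps most likely to fail

Step 13 (the new cascade). The C3–C4 oxirane may ionise, rearrange or be taken by the C13 hydroxyl before the C7 hydroxyl has been released. The fallback uses only known reactions and opens each oxirane in its own operation; it sets out from 25. TBSOTf and 2,6-lutidine give the 13-O-TBS ether F1. The Shi conditions of step 12 give the silylated bis-epoxide F2. TBAF buffered with AcOH at 0 °C opens only the silyl-flanked oxirane (fluoride-induced β-elimination of an epoxysilane) and gives the isolated hydroxy epoxide F3. Catalytic CSA in CH2Cl2 then effects the ordinary 5-exo cyclisation of a γ,δ-epoxy alcohol to 13-O-TBS-uprolide D F4. HF·pyridine removes the silyl ether, and the route is rejoined at 28.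

Step 11. Closure onto the hindered 1,1-disubstituted alkene may be slower than intermolecular metathesis of the terminal alkene or alkene migration, which would lead to oligomerisation. The fallback exchanges the roles of the two unions and sets out from 10 and 21. Cross-metathesis (Hoveyda–Grubbs II, 10 in excess and recovered, geometry again irrelevant) gives the open-chain diol bromide F5. TEMPO/PhI(OAc)2 gives the α-hydroxy aldehyde F6. Indium in THF–H2O at high dilution forms the tethered allylindium F7, which closes the carbocycle at C1–C14 by the same chelated chair addition to give the macrocyclic dihydroxy ester F8. PPTS lactonises it, and the route is rejoined at 25.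

Step 12. Facial selectivity may be poor at the C7=C8 alkene, which sits in a mobile ring and may be a mixture of geometries. The fallback sets C7 at a ketone instead and sets out from 25. One equivalent of buffered mCPBA at −20 °C takes the more nucleophilic allylsilane alkene and gives the epoxysilane F9. AcOH opens it to the C7-epimeric allylic alcohols F10. MnO2 oxidises only the allylic alcohol, giving the enone F11. (S)-Me-CBS with catecholborane at −78 °C (alkenyl group as the large substituent) gives the (7R)-allylic alcohol F12. Shi epoxidation of the single remaining trisubstituted alkene rejoins the route at 27, which is treated with CSA as in step 13.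

Further compounds
F1 | step 13 | 13-O-TBS ether of 25 | C1/C=C(\C[Si](C)(C)C)CCC[C@H](C)[C@@H](O[Si](C)(C)C(C)(C)C)[C@@H]2OC(=O)C(=C)[C@@H]2C/C=C(\C)C1
F2 | step 13 | 13-O-TBS ether of bis-epoxide 26 | C1[C@H]2O[C@]2(C[Si](C)(C)C)CCC[C@H](C)[C@@H](O[Si](C)(C)C(C)(C)C)[C@@H]3OC(=O)C(=C)[C@@H]3C[C@H]4O[C@]4(C)C1
F3 | step 13 | 13-O-TBS ether of hydroxy epoxide 27 | C1[C@@H](O)C(=C)CCC[C@H](C)[C@@H](O[Si](C)(C)C(C)(C)C)[C@@H]2OC(=O)C(=C)[C@@H]2C[C@H]3O[C@]3(C)C1
F4 | step 13 | 13-O-TBS-uprolide D | C=C1CCC[C@H](C)[C@@H](O[Si](C)(C)C(C)(C)C)[C@@H]2OC(=O)C(=C)[C@@H]2C[C@@H](O)[C@]2(C)CC[C@H]1O2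
F5 | step 11 | open-chain diol bromide (cross-metathesis product of 10 and 21, drawn with C6 and C9 trans) | COC(=O)/C(CBr)=C/C/C=C(\C)CC/C=C(\C[Si](C)(C)C)CCC[C@H](C)[C@@H](O)CO
F6 | step 11 | open-chain α-hydroxy aldehyde bromide | COC(=O)/C(CBr)=C/C/C=C(\C)CC/C=C(\C[Si](C)(C)C)CCC[C@H](C)[C@@H](O)C=O
F7 | step 11 | tethered allylindium, drawn as RInBr2 | COC(=O)/C(C[In](Br)Br)=C/C/C=C(\C)CC/C=C(\C[Si](C)(C)C)CCC[C@H](C)[C@@H](O)C=O
F8 | step 11 | macrocyclic 13,14-dihydroxy methyl ester | C1/C=C(\C[Si](C)(C)C)CCC[C@H](C)[C@@H](O)[C@H](O)[C@H](C(=C)C(=O)OC)C/C=C(\C)C1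
F9 | step 12 | 7,8-epoxysilane of 25, both faces | C1C2OC2(C[Si](C)(C)C)CCC[C@H](C)[C@@H](O)[C@@H]3OC(=O)C(=C)[C@@H]3C/C=C(\C)C1
F10 | step 12 | 7-hydroxy-8(19)-ene, C7 epimers | C1C(O)C(=C)CCC[C@H](C)[C@@H](O)[C@@H]2OC(=O)C(=C)[C@@H]2C/C=C(\C)C1
F11 | step 12 | 7-oxo-8(19)-ene (enone) | C1C(=O)C(=C)CCC[C@H](C)[C@@H](O)[C@@H]2OC(=O)C(=C)[C@@H]2C/C=C(\C)C1
F12 | step 12 | (7R)-7-hydroxy-8(19)-ene | C1[C@@H](O)C(=C)CCC[C@H](C)[C@@H](O)[C@@H]2OC(=O)C(=C)[C@@H]2C/C=C(\C)C1
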